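The two binding constants are equal at 26 M⁻¹, so G and Q should hold one common bound share s of their charge. G binds in about 1.54 s, far less time than the 47.6 s of gas transfer. That makes transfer the rate-limiting step and lets s follow dissolved D as x over one plus x, with x the binding constant times [D].

    Q + D ⇌ Q.D (K1 = 26 M⁻¹, k1 = 8.6 M⁻¹ s⁻¹)
    G + D ⇌ G.D (K2 = 26 M⁻¹, k2 = 1.3 M⁻¹ s⁻¹)
    D → E (k3 = 0.0013 s⁻¹)
    X ⇌ D, rate k4*(csat - [D]) (k4 = 0.021 s⁻¹, csat = 46 mM)

common to all: G 0.50 M; Q 0.500 M; X 46 mM (held)
- epsilon: time 10 min
- gamma: time 30 min
- theta: time 90 min

- which of these there is most of at the end, counted by the G in it, epsilon (G.D / G)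
- which of these there is most of at the end, counted by the G in it, gamma (G.D / G)
- which of these there is most of at the end, counted by the G in it, theta (G.D / G)
- the largest of these amounts at the end, in percent of the G charged, epsilon
- the largest of these amounts at the end, in percent of the G charged, gamma
- the largest of these amounts at the end, in percent of the G charged, theta

- at the start none of D is dissolved
- run time (epsilon): 10 min

Where s stops needs no clock. Dissolved D comes to rest where transfer in equals loss to E, and the transfer coefficient divided by transfer plus loss coefficients, a ratio from which time has dropped out, takes the saturation value down to 43.3 mM. That gives s = 53.0%: this is the plateau share, the bound fraction of G once dissolved D stands still. The charges of G and Q do not enter it.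

The charges set the length of the way. Gamma must take up 0.573 M of D, which at the opening uptake of 0.0580 M min⁻¹ takes 9.89 min. Its neighbour with 1.2 M of Q looks nearly the same, with the same gas, the same G and the same plateau share, but it must take up 0.944 M, which takes 16.3 min. So gamma's 30 min holds 3.03 such times and the neighbour's holds 1.84, and we expect gamma close to the plateau and the neighbour somewhat under it.

G.D passes G at s = 0.5, where D is 38.5 mM and net uptake has sunk to 0.006498 M min⁻¹, far less than the opening rate. Taking the mean of those two rates, the 0.538 M needed takes about 16.7 min. So we commit: epsilon, read at 10 min, earlier than that, still has G ahead, while gamma and theta, read later, have G.D ahead near 53.0%. Our hand gives no figure for epsilon.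

The forecast says G at 61% for epsilon, G.D at 52.6% for gamma and G.D at 53% for theta, on the ground that “Gas uptake is the slow step”.

The flask gives G at 61.3% in epsilon, G.D at 52.6% in gamma and G.D at 53.0% in theta. Left ten times as long, epsilon reads 53.0% of G.D at 100 min. Against the plateau share of 53.0%, the neighbour of gamma with 1.2 M of Q stands 3.3 percentage points lower at 30.0 min, with 49.7% of G.D.

The numbers of this flask are invented.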